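**Retrosynthetic overview**

1. The target, 2,4-bis(4-hydroxy-5-methoxynaphthalen-1-yl)-8-methoxynaphthalen-1-ol, is traced back to its tris(benzyl ether) with a free C8 hydroxyl. The endgame is O-methylation at C8, then hydrogenolysis.
2. The strategy rests on ring D of the central naphthalene (C4a, C5, C6, C7, C8, C8a): C5, C6 and C7 carry only hydrogen and C8 carries an oxygen peri to the C1 oxygen. Ring D is cut at C5–C6 and C7–C8, so that C8 is the ester carbon and C5 the ortho-methyl carbon of a pentasubstituted benzoate (ring C), and C6/C7 come from phenyl vinyl sulfoxide.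
3. The benzoate comes from a twofold Suzuki–Miyaura coupling of methyl 2-(benzyloxy)-3,5-dibromo-6-methylbenzoate with a 4-(benzyloxy)-5-methoxynaphthalen-1-yl boronate.
4. The dibromide comes from methyl 2-hydroxy-6-methylbenzoate (bromination, benzylation). The boronate comes from 1,8-dihydroxynaphthalene (monomethylation, para-bromination, benzylation, borylation).
5. Ring order: both outer naphthalenes and ring C are bought in; ring D is the only ring formed, and it is formed last.

Key step: step 8

Assumption: the target SMILES defines no configuration at the two biaryl axes, so they are treated as interconverting rotamers and no atroposelective step is planned. Atom numbers C1 to C8 refer to the central naphthalene of the target throughout.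

**Route**

Step 1
Reactants: 1 1,8-dihydroxynaphthalene
Product: 2 8-methoxynaphthalen-1-ol
Conditions: MeI (1.1 equiv), K2CO3 (1.1 equiv), acetone, reflux
Reagents that add atoms: iodomethane, CI
Why: Williamson mono-O-methylation, in which the monoanion of the peri-diol is held by an intramolecular hydrogen bond so that the second hydroxyl is much less acidic and alkylation should stop after one methyl group.

Step 2
Reactants: 2 8-methoxynaphthalen-1-ol
Product: 3 4-bromo-8-methoxynaphthalen-1-ol
Conditions: N-bromosuccinimide (1.0 equiv), MeCN, -20 to 0 °C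
Reagents that add atoms: N-bromosuccinimide, O=C1CCC(=O)N1Br
Why: electrophilic aromatic bromination, in which the free hydroxyl activates its own ring far more than the methoxy group activates the other and N-bromosuccinimide in MeCN favours the para position C4 of a 1-naphthol over C2.

Step 3
Reactants: 3 4-bromo-8-methoxynaphthalen-1-ol; 4 benzyl bromide
Product: 5 1-(benzyloxy)-4-bromo-8-methoxynaphthalene
Conditions: K2CO3, DMF, 50 °C
Reagents that add atoms: none
Why: Williamson benzylation of the naphthoxide by SN2 displacement on benzyl bromide, with the aryl bromide inert to carbonate in DMF.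

Step 4
Reactants: 5 1-(benzyloxy)-4-bromo-8-methoxynaphthalene
Product: 6 2-[4-(benzyloxy)-5-methoxynaphthalen-1-yl]-4,4,5,5-tetramethyl-1,3,2-dioxaborolane
Conditions: B2pin2, KOAc, PdCl2(dppf) (cat.), 1,4-dioxane, 90 °C
Reagents that add atoms: bis(pinacolato)diboron, CC1(C)OB(OC1(C)C)B1OC(C)(C)C(C)(C)O1
Why: Miyaura borylation (oxidative addition of the aryl bromide to zerovalent palladium, acetate-assisted transmetalation from boron, reductive elimination), giving the pinacol ester because the free boronic acid of this electron-rich 1-naphthyl unit would be prone to protodeboronation.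

Step 5
Reactants: 7 methyl 2-hydroxy-6-methylbenzoate
Product: 8 methyl 3,5-dibromo-2-hydroxy-6-methylbenzoate
Conditions: Br2 (2.1 equiv), AcOH, rt
Reagents that add atoms: bromine, BrBr
Why: electrophilic aromatic bromination, in which hydroxyl and methyl jointly direct to C3 and C5 while C4 is meta to the hydroxyl, and the ionic conditions leave the benzylic methyl untouched.

Step 6
Reactants: 8 methyl 3,5-dibromo-2-hydroxy-6-methylbenzoate; 4 benzyl bromide
Product: 9 methyl 2-(benzyloxy)-3,5-dibromo-6-methylbenzoate
Conditions: K2CO3, DMF, 60 °C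
Reagents that add atoms: none
Why: Williamson benzylation, in which the acidic salicylate-type phenol, although hydrogen-bonded to the ester and flanked by bromine, should give a phenoxide that is alkylated by benzyl bromide in warm DMF.

Step 7
Reactants: 9 methyl 2-(benzyloxy)-3,5-dibromo-6-methylbenzoate; 6 2-[4-(benzyloxy)-5-methoxynaphthalen-1-yl]-4,4,5,5-tetramethyl-1,3,2-dioxaborolane (2.4 equiv)
Product: 10 methyl 2-(benzyloxy)-3,5-bis[4-(benzyloxy)-5-methoxynaphthalen-1-yl]-6-methylbenzoate
Conditions: Pd(OAc)2 (cat.), SPhos, K3PO4, PhMe/H2O, 100 °C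
Reagents that add atoms: none
Why: twofold Suzuki–Miyaura coupling, in which the bulky electron-rich biaryl phosphine SPhos on palladium is suited to ortho-substituted aryl bromides and peri-hindered naphthyl boronates, and the ester flanked by two ortho substituents should resist saponification by aqueous phosphate.

Step 8
Reactants: 10 methyl 2-(benzyloxy)-3,5-bis[4-(benzyloxy)-5-methoxynaphthalen-1-yl]-6-methylbenzoate; 11 phenyl vinyl sulfoxide (racemic)
Product: 14 8-(benzyloxy)-5,7-bis[4-(benzyloxy)-5-methoxynaphthalen-1-yl]naphthalen-1-ol, via keto sulfoxide 12 (not isolated), via dienone tautomer 13 (not isolated)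
Conditions: LiN(iPr)2 (1.05 equiv), THF, -78 °C; 11 (1.2 equiv), -78 to -20 °C; AcOH (1.05 equiv); then PhMe, 90 °C
Reagents that add atoms: none
Why: Proposed new method: LiN(iPr)2 removes a proton from the ortho methyl group of 10 (the most acidic C–H, vinylogous to the ester), the toluate anion adds to the β-carbon of 11 to form C5–C6, and the resulting α-sulfinyl carbanion attacks the neighbouring ester carbon to form C7–C8 with loss of methoxide, giving the lithium enolate of 12; after protonation, heating causes thermal syn-elimination of PhSOH across C6–C7 to give 13, which tautomerises to naphthol 14. The closest known reactions are the Staunton–Weinreb annulation of toluate anions with enoates and enones, the conjugate addition of enolates to aryl vinyl sulfoxides, and the naphthol annulation of sulfinyl-stabilised toluate anions that also ends in thermal loss of PhSOH; the new element is that the sulfoxide sits on the two-carbon acceptor. Ring D closes by a 6-exo-trig Claisen (Dieckmann-type) acyl substitution. No stereocentre remains, since the carbon and sulfur centres of 12 form as a diastereomer mixture and every isomer has a syn β-hydrogen at C6 for the elimination. The step needs chemoselectivity for lateral deprotonation and for Michael addition ahead of any attack on an ester; the ester of 10, flanked by the benzyloxy and methyl groups, is shielded against self-condensation, and only about one equivalent of base is used so that no free amide base is left to metalate or add to 11. Regiochemistry is not in question, because the methyl and ester carbons are fixed as C5 and C8.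

Step 9
Reactants: 14 8-(benzyloxy)-5,7-bis[4-(benzyloxy)-5-methoxynaphthalen-1-yl]naphthalen-1-ol
Product: 15 1-(benzyloxy)-2,4-bis[4-(benzyloxy)-5-methoxynaphthalen-1-yl]-8-methoxynaphthalene
Conditions: MeI, K2CO3, DMF, 40 °C
Reagents that add atoms: iodomethane, CI
Why: Williamson O-methylation of the only free hydroxyl, which is hydrogen-bonded to the peri benzyloxy oxygen but should still be deprotonated by carbonate in DMF.

Step 10
Reactants: 15 1-(benzyloxy)-2,4-bis[4-(benzyloxy)-5-methoxynaphthalen-1-yl]-8-methoxynaphthalene
Product: 16 2,4-bis(4-hydroxy-5-methoxynaphthalen-1-yl)-8-methoxynaphthalen-1-ol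
Conditions: H2 (1 atm), Pd on carbon, THF/MeOH, rt
Reagents that add atoms: none
Why: heterogeneous hydrogenolysis of the three aryl benzyl ethers, under neutral conditions that should leave the methyl ethers, the naphthalene rings and the electron-rich naphthols untouched.

**Compound list**

1 | 1,8-dihydroxynaphthalene | Oc1cccc2cccc(O)c12 | starting material
2 | 8-methoxynaphthalen-1-ol | COc1cccc2cccc(O)c12 | intermediate
3 | 4-bromo-8-methoxynaphthalen-1-ol | COc1cccc2c(Br)ccc(O)c12 | intermediate
4 | benzyl bromide | BrCc1ccccc1 | starting material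
5 | 1-(benzyloxy)-4-bromo-8-methoxynaphthalene | COc1cccc2c(Br)ccc(OCc3ccccc3)c12 | intermediate
6 | 2-[4-(benzyloxy)-5-methoxynaphthalen-1-yl]-4,4,5,5-tetramethyl-1,3,2-dioxaborolane | COc1cccc2c(B3OC(C)(C)C(C)(C)O3)ccc(OCc3ccccc3)c12 | intermediate
7 | methyl 2-hydroxy-6-methylbenzoate | COC(=O)c1c(C)cccc1O | starting material
8 | methyl 3,5-dibromo-2-hydroxy-6-methylbenzoate | COC(=O)c1c(C)c(Br)cc(Br)c1O | intermediate
9 | methyl 2-(benzyloxy)-3,5-dibromo-6-methylbenzoate | COC(=O)c1c(C)c(Br)cc(Br)c1OCc1ccccc1 | intermediate
10 | methyl 2-(benzyloxy)-3,5-bis[4-(benzyloxy)-5-methoxynaphthalen-1-yl]-6-methylbenzoate | COC(=O)c1c(C)c(-c2ccc(OCc3ccccc3)c3c(OC)cccc23)cc(-c2ccc(OCc3ccccc3)c3c(OC)cccc23)c1OCc1ccccc1 | intermediate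
11 | phenyl vinyl sulfoxide (racemic) | C=CS(=O)c1ccccc1 | starting material
12 | 8-(benzyloxy)-5,7-bis[4-(benzyloxy)-5-methoxynaphthalen-1-yl]-2-(phenylsulfinyl)-3,4-dihydronaphthalen-1(2H)-one (keto sulfoxide; diastereomer mixture; not isolated) | O=C1C(S(=O)c2ccccc2)CCc2c(-c3ccc(OCc4ccccc4)c4c(OC)cccc34)cc(-c3ccc(OCc4ccccc4)c4c(OC)cccc34)c(OCc3ccccc3)c12 | intermediate
13 | 8-(benzyloxy)-5,7-bis[4-(benzyloxy)-5-methoxynaphthalen-1-yl]naphthalen-1(4H)-one (dienone tautomer; not isolated) | O=C1C=CCc2c(-c3ccc(OCc4ccccc4)c4c(OC)cccc34)cc(-c3ccc(OCc4ccccc4)c4c(OC)cccc34)c(OCc3ccccc3)c12 | intermediate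
14 | 8-(benzyloxy)-5,7-bis[4-(benzyloxy)-5-methoxynaphthalen-1-yl]naphthalen-1-ol | Oc1cccc2c(-c3ccc(OCc4ccccc4)c4c(OC)cccc34)cc(-c3ccc(OCc4ccccc4)c4c(OC)cccc34)c(OCc3ccccc3)c12 | intermediate
15 | 1-(benzyloxy)-2,4-bis[4-(benzyloxy)-5-methoxynaphthalen-1-yl]-8-methoxynaphthalene | COc1cccc2c(-c3ccc(OCc4ccccc4)c4c(OC)cccc34)cc(-c3ccc(OCc4ccccc4)c4c(OC)cccc34)c(OCc3ccccc3)c12 | intermediate
16 | 2,4-bis(4-hydroxy-5-methoxynaphthalen-1-yl)-8-methoxynaphthalen-1-ol | COc1cccc2c(-c3cc(-c4ccc(O)c5c(OC)cccc45)c4cccc(OC)c4c3O)ccc(O)c12 | target

**Step count and risks**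

Total steps: 10. Longest linear sequence: 8 steps (steps 1, 2, 3, 4, 7, 8, 9, 10).

Steps most likely to fail:

1. Step 8 (proposed annulation). Conjugate addition to the weakly electrophilic vinyl sulfoxide may be slow at temperatures where the toluate anion is stable. Proton transfer may quench the α-sulfinyl carbanion before it closes onto the hindered ester. The new naphthol may be sulfenylated by the PhSOH released on heating. Fallback, by known reaction types only, taking ring D from a preformed naphthalene: it sets out from 2 and returns at 15. Compound 2 is brominated ortho and para to the hydroxyl (N-bromosuccinimide, 2 equiv, MeCN) to 2,4-dibromo-8-methoxynaphthalen-1-ol F1. This is benzylated with 4 (K2CO3, DMF) to 1-(benzyloxy)-2,4-dibromo-8-methoxynaphthalene F2. A twofold Suzuki–Miyaura coupling of F2 with 6 (Pd(OAc)2, SPhos, K3PO4, PhMe/H2O) should give 15, and step 10 follows.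

2. Step 7 (twofold coupling). Protodeboronation of the electron-rich naphthyl boronate may outrun the second, more hindered coupling, so that the reaction stalls after one arylation. Fallback by Negishi coupling: it sets out from 5 and 9 and returns at 10. Bromine–lithium exchange on 5 (n-BuLi, THF, -78 °C) gives [4-(benzyloxy)-5-methoxynaphthalen-1-yl]lithium F3. Transmetalation with ZnCl2 gives [4-(benzyloxy)-5-methoxynaphthalen-1-yl]zinc chloride F4. F4 is coupled under anhydrous conditions with 9 (Pd(OAc)2, SPhos, THF, 60 °C) to give 10.

3. Step 2 (para-bromination). Bromination ortho to the hydroxyl and overbromination of the activated naphthol may erode the regioselectivity. Fallback in which an alkoxy group, not a free hydroxyl, directs the bromine: it sets out from 1 and returns at 5.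
   - Compound 1 is monobenzylated with 4 (K2CO3, acetone) to 8-(benzyloxy)naphthalen-1-ol F5.
   - Acetylation (Ac2O, pyridine) gives 8-(benzyloxy)naphthalen-1-yl acetate F6.
   - Bromination with N-bromosuccinimide in MeCN, para to the benzyloxy group on the ring not deactivated by the acetoxy group, gives 8-(benzyloxy)-5-bromonaphthalen-1-yl acetate F7.
   - Acetate cleavage (K2CO3, MeOH) gives 8-(benzyloxy)-5-bromonaphthalen-1-ol F8.
   - O-Methylation (MeI, K2CO3, DMF) gives 5.

**Further compounds**

F1 | step 8 | 2,4-dibromo-8-methoxynaphthalen-1-ol | COc1cccc2c(Br)cc(Br)c(O)c12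
F2 | step 8 | 1-(benzyloxy)-2,4-dibromo-8-methoxynaphthalene | COc1cccc2c(Br)cc(Br)c(OCc3ccccc3)c12
F3 | step 7 | [4-(benzyloxy)-5-methoxynaphthalen-1-yl]lithium | [Li]c1ccc(OCc2ccccc2)c2c(OC)cccc12
F4 | step 7 | [4-(benzyloxy)-5-methoxynaphthalen-1-yl]zinc chloride | Cl[Zn]c1ccc(OCc2ccccc2)c2c(OC)cccc12
F5 | step 2 | 8-(benzyloxy)naphthalen-1-ol | Oc1cccc2cccc(OCc3ccccc3)c12
F6 | step 2 | 8-(benzyloxy)naphthalen-1-yl acetate | CC(=O)Oc1cccc2cccc(OCc3ccccc3)c12
F7 | step 2 | 8-(benzyloxy)-5-bromonaphthalen-1-yl acetate | CC(=O)Oc1cccc2c(Br)ccc(OCc3ccccc3)c12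
F8 | step 2 | 8-(benzyloxy)-5-bromonaphthalen-1-ol | Oc1cccc2c(Br)ccc(OCc3ccccc3)c12
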